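**Retrosynthetic overview**
1. Dihydropyranone ring (formed last): lactonisation of the C5–OH onto C1 of a δ-hydroxy-β-keto tert-butyl ester; C2–C3 by Claisen condensation on a C3 methyl ester.
2. C7–OH: 1,3-syn reduction of a C7 ketone directed by the C5–OH; C5 comes with the commercial (3R)-ylide (rosuvastatin side-chain reagent).
3. C9–O: hemiacetal oxa-conjugate addition from the C11 oxygen onto the C7 enone; this closes a temporary 1,3-dioxane (first ring formed) and fixes 9,11-syn.
4. C8=C9: Wittig reaction of the ylide with (S)-3-silyloxydodecanal.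
5. C11–O: enantioselective amine-catalysed oxa-Michael addition of a silanol to (E)-dodec-2-enal.

Assumption: the diarylprolinol silyl ether blocks the iminium face on the side of its CAr2(OSiMe3) group, as in its known conjugate additions, so the (R)-catalyst gives (S)-4; if the observed sense is opposite, the (S)-catalyst is used.
Assumption: the target is the enol tautomer of the β-keto-δ-lactone, as drawn; locants C1–C20 in the text follow the target chain (C1 = lactone carbonyl, C20 = chain terminus).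

**Step 1**
Reactants: 1 (E)-dodec-2-enal; 2 triphenylsilanol; 3 methyl (3R)-3-[(tert-butyldimethylsilyl)oxy]-5-oxo-6-(triphenylphosphoranylidene)hexanoate
Product: 5 methyl (3R,6E,9S)-3-[(tert-butyldimethylsilyl)oxy]-5-oxo-9-[(triphenylsilyl)oxy]octadec-6-enoate, via silyloxy aldehyde 4 (not isolated)
Conditions: 1 (1.0 equiv), 2 (3 equiv), (R)-2-{bis[3,5-bis(trifluoromethyl)phenyl][(trimethylsilyl)oxy]methyl}pyrrolidine (10 mol%), PhCO2H (10 mol%), PhMe, 4 °C; SiO2 plug; then 3 (1.2 equiv), PhMe, 45 °C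
Reagents that add atoms: triphenylsilanol (2), O[Si](c1ccccc1)(c1ccccc1)c1ccccc1
Why: Proposed new method: iminium-catalysed enantioselective oxa-Michael addition of a triorganosilanol to an enal – the catalyst converts 1 into an E,s-trans iminium ion with one face blocked, Ph3SiOH (an O–H acid of about the strength of the oximes and phenols that already add under such conditions, H-bond-activated by benzoate) attacks C3 from the open face and sets C11 as S, enamine hydrolysis releases 4 already O-protected, and Wittig trapping by the keto-stabilised ylide 3 takes the aldehyde out of the retro-addition equilibrium and gives the E-enone; closest known reaction type: amine-catalysed oxa-Michael β-hydroxylation of enals with oximes (and the related H2O2 epoxidation) followed by Wittig olefination.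

**Step 2**
Reactants: 5 methyl (3R,6E,9S)-3-[(tert-butyldimethylsilyl)oxy]-5-oxo-9-[(triphenylsilyl)oxy]octadec-6-enoate; 6 acetaldehyde
Product: 8 methyl (3R)-3-[(tert-butyldimethylsilyl)oxy]-6-[(2S,4S,6S)-2-methyl-6-nonyl-1,3-dioxan-4-yl]-5-oxohexanoate, via hydroxy enone 7 (not isolated)
Conditions: Bi(NO3)3·5H2O (10 mol%), MeCHO (5 equiv), CH2Cl2, rt
Reagents that add atoms: acetaldehyde (6), CC=O
Why: Bismuth(III)-mediated two-component hemiacetal/oxa-conjugate addition (Evans-type tethered oxa-Michael): the Ph3Si ether (about 50 times more acid-labile than the TBS ether) is cleaved in situ, and the hemiacetal of 7 with acetaldehyde adds to the activated enone through a chair transition state with nonyl, methyl and the side chain equatorial, giving the 2,4,6-cis dioxane and hence the 9,11-syn C–O pair.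

**Step 3**
Reactants: 8 methyl (3R)-3-[(tert-butyldimethylsilyl)oxy]-6-[(2S,4S,6S)-2-methyl-6-nonyl-1,3-dioxan-4-yl]-5-oxohexanoate
Product: 9 methyl (3R)-3-hydroxy-6-[(2S,4S,6S)-2-methyl-6-nonyl-1,3-dioxan-4-yl]-5-oxohexanoate
Conditions: HF·pyridine, pyridine, THF, 0 °C to rt
Reagents that add atoms: none
Why: Fluoride desilylation under buffered, non-basic conditions removes the TBS ether without touching the acetal or causing β-elimination or retro-oxa-Michael of the β-alkoxy ketone; no stereocentre is affected.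

**Step 4**
Reactants: 9 methyl (3R)-3-hydroxy-6-[(2S,4S,6S)-2-methyl-6-nonyl-1,3-dioxan-4-yl]-5-oxohexanoate
Product: 10 methyl (3R,5S)-3,5-dihydroxy-6-[(2S,4R,6S)-2-methyl-6-nonyl-1,3-dioxan-4-yl]hexanoate
Conditions: Et2BOMe (1.1 equiv), NaBH4, THF–MeOH 4:1, −78 °C; AcOH; MeOH co-evaporation
Reagents that add atoms: none
Why: Narasaka–Prasad reduction: the diethylboron chelate of the β-hydroxy ketone takes external hydride axially and gives the 1,3-syn diol, so C7 is set syn to C5 (the descriptor at dioxane C4 changes only because CIP priorities change).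

**Step 5**
Reactants: 10 methyl (3R,5S)-3,5-dihydroxy-6-[(2S,4R,6S)-2-methyl-6-nonyl-1,3-dioxan-4-yl]hexanoate; 11 tert-butyl acetate
Product: 12 tert-butyl (5R,7S)-5,7-dihydroxy-8-[(2S,4R,6S)-2-methyl-6-nonyl-1,3-dioxan-4-yl]-3-oxooctanoate
Conditions: 11 (5 equiv), LDA (5 equiv), THF, −78 °C; then 10, −78 to −30 °C; aq NH4Cl
Reagents that add atoms: tert-butyl acetate (11), CC(=O)OC(C)(C)C
Why: Crossed Claisen condensation: excess lithium enolate of tert-butyl acetate acylates at the methyl ester (directly or through the δ-lactone formed by the C7 alkoxide), and the β-keto ester is protected as its enolate until quench, as known for unprotected β-hydroxy esters; no stereocentre is touched.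

**Step 6**
Reactants: 12 tert-butyl (5R,7S)-5,7-dihydroxy-8-[(2S,4R,6S)-2-methyl-6-nonyl-1,3-dioxan-4-yl]-3-oxooctanoate
Product: 13 (6R)-4-hydroxy-6-[(2R,4S,6S)-2,4,6-trihydroxypentadecyl]-5,6-dihydro-2H-pyran-2-one
Conditions: TFA, CH2Cl2, 0 °C; then TFA–H2O 9:1, rt
Reagents that add atoms: none
Why: Acid-mediated tert-butyl ester cleavage with δ-lactonisation (C5–OH onto C1; six-membered ring favoured over the eight-membered one from C7–OH), then aqueous-acid hydrolysis of the ethylidene acetal; the β-keto lactone is obtained as its enol and no stereocentre is touched.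

**Compound list**
1 | (E)-dodec-2-enal | CCCCCCCCC/C=C/C=O | starting material
2 | triphenylsilanol | O[Si](c1ccccc1)(c1ccccc1)c1ccccc1 | starting material
3 | methyl (3R)-3-[(tert-butyldimethylsilyl)oxy]-5-oxo-6-(triphenylphosphoranylidene)hexanoate | COC(=O)C[C@H](O[Si](C)(C)C(C)(C)C)CC(=O)C=P(c1ccccc1)(c1ccccc1)c1ccccc1 | starting material
4 | (3S)-3-[(triphenylsilyl)oxy]dodecanal | CCCCCCCCC[C@H](O[Si](c1ccccc1)(c1ccccc1)c1ccccc1)CC=O | intermediate
5 | methyl (3R,6E,9S)-3-[(tert-butyldimethylsilyl)oxy]-5-oxo-9-[(triphenylsilyl)oxy]octadec-6-enoate | CCCCCCCCC[C@H](O[Si](c1ccccc1)(c1ccccc1)c1ccccc1)C/C=C/C(=O)C[C@@H](O[Si](C)(C)C(C)(C)C)CC(=O)OC | intermediate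
6 | acetaldehyde | CC=O | starting material
7 | methyl (3R,6E,9S)-3-[(tert-butyldimethylsilyl)oxy]-9-hydroxy-5-oxooctadec-6-enoate | CCCCCCCCC[C@H](O)C/C=C/C(=O)C[C@@H](O[Si](C)(C)C(C)(C)C)CC(=O)OC | intermediate
8 | methyl (3R)-3-[(tert-butyldimethylsilyl)oxy]-6-[(2S,4S,6S)-2-methyl-6-nonyl-1,3-dioxan-4-yl]-5-oxohexanoate | CCCCCCCCC[C@H]1C[C@@H](CC(=O)C[C@@H](O[Si](C)(C)C(C)(C)C)CC(=O)OC)O[C@@H](C)O1 | intermediate
9 | methyl (3R)-3-hydroxy-6-[(2S,4S,6S)-2-methyl-6-nonyl-1,3-dioxan-4-yl]-5-oxohexanoate | CCCCCCCCC[C@H]1C[C@@H](CC(=O)C[C@@H](O)CC(=O)OC)O[C@@H](C)O1 | intermediate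
10 | methyl (3R,5S)-3,5-dihydroxy-6-[(2S,4R,6S)-2-methyl-6-nonyl-1,3-dioxan-4-yl]hexanoate | CCCCCCCCC[C@H]1C[C@@H](C[C@@H](O)C[C@@H](O)CC(=O)OC)O[C@@H](C)O1 | intermediate
11 | tert-butyl acetate | CC(=O)OC(C)(C)C | starting material
12 | tert-butyl (5R,7S)-5,7-dihydroxy-8-[(2S,4R,6S)-2-methyl-6-nonyl-1,3-dioxan-4-yl]-3-oxooctanoate | CCCCCCCCC[C@H]1C[C@@H](C[C@@H](O)C[C@@H](O)CC(=O)CC(=O)OC(C)(C)C)O[C@@H](C)O1 | intermediate
13 | (6R)-4-hydroxy-6-[(2R,4S,6S)-2,4,6-trihydroxypentadecyl]-5,6-dihydro-2H-pyran-2-one | CCCCCCCCC[C@H](O)C[C@H](O)C[C@@H](O)C[C@@H]1CC(O)=CC(=O)O1 | target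

**Totals**
Total step count: 6. Longest linear sequence: 6 steps (1 or 3 to 13).

**Steps most likely to fail and fallbacks**

Step 1 (the proposed new silanol oxa-Michael addition). The silanol may add too slowly, the addition may revert before the Wittig trapping, or the ee may be low. The fallback uses known chemistry, sets out from 1 and comes back at 7. Compound 1 is epoxidised with 35% H2O2 and the same (R)-diarylprolinol silyl ether (10 mol%, CH2Cl2, rt) to (2R,3S)-3-nonyloxirane-2-carbaldehyde F1. Without isolation, ylide 3 is added to give methyl (3R,6E)-3-[(tert-butyldimethylsilyl)oxy]-7-[(2S,3S)-3-nonyloxiran-2-yl]-5-oxohept-6-enoate F2. Palladium-catalysed formate hydrogenolysis of this vinyl epoxide (Pd2(dba)3·CHCl3, n-Bu3P, HCO2H, Et3N, dioxane, rt) puts hydride on the allylic carbon C10 and leaves the C11–O bond intact. This gives the hydroxy enone 7, which is isolated and submitted to the step 2 conditions.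

Step 5 (Claisen condensation on the unprotected 1,3-diol). The polyalkoxide may react sluggishly, or eliminate or lactonise unproductively. The fallback sets out from 10 and comes back at 13. Compound 10 is protected with 2,2-dimethoxypropane and PPTS as methyl 2-[(4R,6R)-2,2-dimethyl-6-{[(2S,4S,6S)-2-methyl-6-nonyl-1,3-dioxan-4-yl]methyl}-1,3-dioxan-4-yl]acetate F3. Claisen condensation with the lithium enolate of tert-butyl acetate (2.5 equiv, THF, −78 to −30 °C) then gives tert-butyl 4-[(4R,6R)-2,2-dimethyl-6-{[(2S,4S,6S)-2-methyl-6-nonyl-1,3-dioxan-4-yl]methyl}-1,3-dioxan-4-yl]-3-oxobutanoate F4. TFA–H2O 9:1 removes both acetals and the tert-butyl group and closes the lactone to 13.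

Step 6 (one-pot acidolysis, lactonisation and acetal hydrolysis). The ethylidene acetal may need acid or time that the β-keto lactone does not tolerate (ring opening and decarboxylation). The fallback sets out from 12 and comes back at 13. Anhydrous TFA in CH2Cl2 at 0 °C only closes the lactone and gives (6R)-4-hydroxy-6-{(2R)-2-hydroxy-3-[(2S,4R,6S)-2-methyl-6-nonyl-1,3-dioxan-4-yl]propyl}-5,6-dihydro-2H-pyran-2-one F5. The acetal is then removed without water by transthioacetalisation (propane-1,3-dithiol, BF3·OEt2, CH2Cl2, 0 °C) to give 13.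

**Further compounds**
F1 | step 1 | (2R,3S)-3-nonyloxirane-2-carbaldehyde | CCCCCCCCC[C@@H]1O[C@H]1C=O
F2 | step 1 | methyl (3R,6E)-3-[(tert-butyldimethylsilyl)oxy]-7-[(2S,3S)-3-nonyloxiran-2-yl]-5-oxohept-6-enoate | CCCCCCCCC[C@@H]1O[C@H]1/C=C/C(=O)C[C@@H](O[Si](C)(C)C(C)(C)C)CC(=O)OC
F3 | step 5 | methyl 2-[(4R,6R)-2,2-dimethyl-6-{[(2S,4S,6S)-2-methyl-6-nonyl-1,3-dioxan-4-yl]methyl}-1,3-dioxan-4-yl]acetate | CCCCCCCCC[C@H]1C[C@@H](C[C@@H]2C[C@H](CC(=O)OC)OC(C)(C)O2)O[C@@H](C)O1
F4 | step 5 | tert-butyl 4-[(4R,6R)-2,2-dimethyl-6-{[(2S,4S,6S)-2-methyl-6-nonyl-1,3-dioxan-4-yl]methyl}-1,3-dioxan-4-yl]-3-oxobutanoate | CCCCCCCCC[C@H]1C[C@@H](C[C@@H]2C[C@H](CC(=O)CC(=O)OC(C)(C)C)OC(C)(C)O2)O[C@@H](C)O1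
F5 | step 6 | (6R)-4-hydroxy-6-{(2R)-2-hydroxy-3-[(2S,4R,6S)-2-methyl-6-nonyl-1,3-dioxan-4-yl]propyl}-5,6-dihydro-2H-pyran-2-one | CCCCCCCCC[C@H]1C[C@@H](C[C@@H](O)C[C@@H]2CC(O)=CC(=O)O2)O[C@@H](C)O1
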